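All runs come from a simulation on assumed constants.

The quick number for the oak flask is reckoned from the surplus s, charged initiator D minus charged J 0.0800 mM, since D that J takes starts no chain.

common to all: Q 0.050 M; J 0.17 mM

| flask | D | remark | time |
|---|---|---|---|
| oak | 0.25 mM | the very flask that is asked about, followed so far |  |
| maple | 0.12 mM | run made earlier |  |
| flask | 0.25 mM |  | 5.0 h |

oak run (percent of the Q charged)

| time / min | L / % | Q / % |
|---|---|---|
| 5.00 | 0 | 98.4 |
| 12.0 | 0.6 | 97.3 |
| 25.0 | 2.3 | 91.4 |
| 60.0 | 6.8 | 79.8 |

maple run (percent of the Q charged)

| time / h | L / % | Q / % |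
|---|---|---|
| 0.667 | 1.1 | 89.2 |
| 2.00 | 0.8 | 67.6 |
| 3.00 | 3.0 | 58.8 |
| 5.00 | 0.4 | 40.1 |

(standard deviation of a reading: 1 percentage point)

- average number of monomer units in a chain (chains begun, living or dead) at 5.0 h
- part of the Q that has reacted at 5.0 h

- the average divides the monomer in chains by the number of chains begun, living and dead together
- the numbers in the tables scatter by 1 percentage point (one standard deviation)
- reactions considered so far: Q -> Z; D + J -> G; Q + D -> E + L; Q + D -> X; Q + E -> L + E
- the earlier runs do not show the number of chains; that part of a forecast is a guess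

The maple flask, with J above D, shows L, the monomer in chains, no higher than 3.0%, yet its free monomer Q reads 40.1% at 5.00 h. That reads as a background loss of 0.183 /h.

In the oak flask, L climbs from 2.3% to 6.8% between 25.0 min and 60.0 min. Divided by the mean Q, this reads as growth of 0.0901 /h. Freezing the living end E makes this growth pseudo-first-order in Q, and it is taken as proportional to s.

The two losses add to 0.273 /h, so c, the part of Q reacted, is reckoned at 74.4% for 5.0 h. The growth share of that puts L near 12.3 mM. Each chain begun costs one D and J is taken to claim its whole charge, so chains are reckoned within s and dp, the average chain length, starts from 154. Any part of s that starts no chain lifts dp by an amount these runs do not show, so that figure is a guessed floor.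

The forecast gave c 74%, close to this reckoning, and dp 190, above this floor, “though this is a guess”.

The flask gives dp 437 and c 75.8%.

    Q → Z (k = 0.00280 /min)
    D + J → G (k = 5500 /M/min)
    Q + D → E + L (k = 0.180 /M/min)
    Q + D → X (k = 0.240 /M/min)
    Q + E → L + E, rate k5*[E]*[Q] (k = 69.0 /M/min)

In the oak flask, E stands at 3.33 × 10⁻⁵ M at 5.00 h, so chains took 41.6% of s. The neighbour, the same flask with J at 6.8 × 10⁻⁵ M, has a surplus of 0.182 mM. Growth scaled by surplus gives a total loss of 0.388 /h, hence c of 85.6%. The same share gives 0.0758 mM of chains, and its L of 49.5% then gives dp 327. That neighbour flask itself gives c 87.9% and dp 337.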